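In a one-step world substrate falls as exp(−τ), and τ, the dose, meaning the time integral of the pseudo-first-order rate, can be read from the fraction A of substrate left as τ = −ln A, whatever the clock says. You wanted a quick number for these two flasks:

- which of the two ends with the higher share of target in all that became target or over-reacted product ("neither" if they lie within 2 percentage points) (amber / red / neither)
- share of target in all that became target or over-reacted product, amber
- share of target in all that became target or over-reacted product, red

in all of them: substrate 0.86 M; reagent in the second phase 1.05 equiv

| flask | protic impurity | remark | time | volume of the second phase over the first |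
|---|---|---|---|---|
| Tuesday's | 0.33 M | run made earlier |  |  |
| Saturday's | 1 M | run made earlier |  |  |
| amber | 0.860 M |  | 2.0 h | 1.0 |
| red | 0.300 M |  | 1.0 h | 1.0 |

| run | time / min | target / % | over-reacted product / % | substrate / % |
|---|---|---|---|---|
| Tuesday's | 6.00 | 1.6 | 0.7 | 97.9 |
| Tuesday's | 12.0 | 6.0 | 0.2 | 94.0 |
| Tuesday's | 25.0 | 17.0 | 1.0 | 82.1 |
| Tuesday's | 40.0 | 28.0 | 2.4 | 69.6 |
| Tuesday's | 80.0 | 43.0 | 8.2 | 49.3 |
| Saturday's | 6.00 | 2.1 | 0.3 | 98.0 |
| Saturday's | 12.0 | 5.9 | 0.1 | 94.0 |
| Saturday's | 25.0 | 15.7 | 0.6 | 84.0 |
| Saturday's | 40.0 | 26.0 | 1.6 | 72.7 |
| Saturday's | 80.0 | 39.9 | 5.9 | 54.8 |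

(readings scatter by 0.3 percentage points)

- in the second phase: reagent in the second phase; everything else is in the first
- charges count per volume of the first phase; a concentration in a rate is the amount of a species over the volume of its own phase; every rate counts per litre of the first phase
- the earlier runs were read with a standard deviation of 0.3 percentage points
- the earlier runs hold the two phases in the same ratio of volumes as the flask asked about

I treat the over-reacted product Q as a correction to that world: I take it to form from the target P through the same reagent. Reagent supply and quenching then change how fast τ grows, but not ρ = Q/P at a given τ, and early on ρ rises in step with τ. From the last readings: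

Tuesday: τ = 0.707, g = ρ/τ = 0.270

Saturday: τ = 0.601, g = 0.246

I carry their mean, 0.258, the over-reaction per unit of dose. Your hunch was that impurity separates the flasks. But 1 M against 0.33 M leaves g at those two close readings, so I let impurity move τ, not g.

Red sits near Tuesday's impurity, halfway between its last two readings. Amber sits near Saturday's and needs one more interval, whose dose I shrink by the ratio seen between Saturday's two intervals.

Red: τ = 0.535, share = 1/(1 + gτ) = 87.9%

Amber: τ = 0.852, share = 82.0%

So I say red, whose dose is smaller. The forecast gives 83% for amber and 87.8% for red, a little above me on amber, and also picks red: “Red ends higher, mainly because it stops at lower conversion.”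

The flasks give 83.6% for amber and 88.5% for red, so red leads by 4.9 percentage points against a margin of 2 points.

    reagent in the reaction phase ⇌ reagent in the second phase, rate k1*([reagent in the reaction phase] - [reagent in the second phase]/K1) per volume of the first phase (partition coefficient = 0.520, kL = 0.0137 min⁻¹)
    substrate + reagent in the reaction phase → target (k = 0.0511 M⁻¹ min⁻¹)
    reagent in the reaction phase + target → over-reacted product (k = 0.0208 M⁻¹ min⁻¹)
    reagent in the reaction phase + protic impurity → quenched reagent (k = 0.0174 M⁻¹ min⁻¹)

Amber has not come to rest at 2.00 h: substrate stands at 45.1%, and reagent in the second phase at 9.80%. From its substrate at that time, g gives 83.0%, against 83.6%. At 20.0 h amber holds 36.8% substrate, 50.2% target and 13.0% over-reacted product, and the share is 79.5%. Amber read earlier, at 8.0 h, already has 37% substrate left, where g gives 79.6% against 79.5%. Red, left until 10.0 h, goes from 57.2% to 27.1% substrate, and its share falls to 73.3%.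

(The runs are simulated with made-up constants, noise included.)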